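Ring B of the bicyclo[3.3.1]nonane (C1, C9, C5, C6, C7, C8; C1 carries the hydroxyalkyl chain, C5 the lavandulyl-type chain, C7 the prenyl group, C8 the gem-dimethyl, C9 is the bridging carbonyl) is disconnected at C6–C7 and C1–C9. The pieces are an α-substituted acrylate (C6, C5, C9) and the side-chain carbanion of a 6-alkyl-4-methoxy-2-pyranone. The pyranone is a masked triketide: its ring oxygen marks C8 as a latent carbonyl flanked by nucleophilic C7 and C1, and it already holds C2–C4. One Michael–Claisen operation forms both bonds and gives a chromenedione. Double methyl-cuprate addition then expels the lactone oxygen from C8, and the freed C4 carboxyl later acylates C5 to close ring A.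

Key step: step 8

Remarks on the chemistry:
- Atom numbers are those of the target's bicyclo[3.3.1]nonane skeleton (C2 ketone, C3 aroyl carbon, C4 enol carbon).
- The target is drawn as the 4-hydroxy-2-oxo tautomer; the enol tautomers interconvert, so the free 2,4-dione enol obtained in step 17 is the same compound.
- C7 is not controlled in this route. It stays epimerisable until step 9, is fixed there with no bias from the remote side-chain centre, and both C7 series are carried to step 13, where they are separated as diastereomeric bicycles. C5 stays epimerisable until the ring closure of step 13 sets it.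

Step 1
Reactants: 1 (S)-4-benzyloxazolidin-2-one; 2 3-methylbut-2-enoyl chloride
Product: 3 (S)-4-benzyl-3-(3-methylbut-2-enoyl)oxazolidin-2-one
Conditions: n-BuLi, THF, −78 °C; then 2, −78 → 0 °C
Reagents that add atoms: none
Why: N-acylation of the lithiated Evans auxiliary by the acid chloride; no new stereocentre.

Step 2
Reactants: 3; 4 1-bromo-3-methylbut-2-ene (prenyl bromide)
Product: 5 (S)-4-benzyl-3-[(2S)-5-methyl-2-(prop-1-en-2-yl)hex-4-enoyl]oxazolidin-2-one
Conditions: NaHMDS, THF, −78 °C; then 4, −78 → −20 °C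
Reagents that add atoms: none
Why: Evans deconjugative α-alkylation of the chelated sodium dienolate (γ-deprotonation of the s-cis enoyl imide), with the allylic bromide entering anti to the benzyl group, should set the side-chain centre as (2S).

Step 3
Reactants: 5
Product: 6 (S)-lavandulol, (2S)-5-methyl-2-(prop-1-en-2-yl)hex-4-en-1-ol
Conditions: LiBH4, Et2O, H2O (1 equiv), 0 °C
Reagents that add atoms: none
Why: Reductive cleavage of the acyl oxazolidinone to the primary alcohol without touching the β,γ-unsaturated stereocentre; the auxiliary is recovered.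

Step 4
Reactants: 6
Product: 7 (S)-lavandulyl iodide, (3S)-3-(iodomethyl)-2,6-dimethylhepta-1,5-diene
Conditions: I2, PPh3, imidazole, CH2Cl2, 0 °C
Reagents that add atoms: iodine, II
Why: Appel-type iodination of the primary alcohol; the stereocentre is not involved.

Step 5
Reactants: 7; 8 trimethyl phosphonoacetate
Product: 9 methyl (4R)-2-(dimethoxyphosphoryl)-7-methyl-4-(prop-1-en-2-yl)oct-6-enoate (mixture at C2)
Conditions: NaH, DMSO, 20 → 60 °C
Reagents that add atoms: none
Why: SN2 alkylation of the stabilised phosphonoacetate anion by the primary iodide; the new centre at C2 is lost in step 6.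

Step 6
Reactants: 9
Product: 10 methyl (4R)-7-methyl-2-methylidene-4-(prop-1-en-2-yl)oct-6-enoate
Conditions: aq. HCHO, K2CO3, THF, 20 → 60 °C
Reagents that add atoms: formaldehyde, C=O
Why: Horner–Wadsworth–Emmons methylenation gives the α-substituted acrylate that later supplies C6, C5 and C9.

Step 7
Reactants: 11 4-methoxy-6-methyl-2H-pyran-2-one; 4
Product: 12 4-methoxy-6-(4-methylpent-3-en-1-yl)-2H-pyran-2-one
Conditions: LDA, THF, DMPU, −78 °C; then 4, −78 → −30 °C
Reagents that add atoms: none
Why: Lateral lithiation of the 6-methyl group of the 4-methoxy-2-pyranone and SN2 alkylation places the future C7 prenyl group.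

Step 8
Reactants: 12; 10
Product: 14 4-methoxy-8-(3-methylbut-2-en-1-yl)-6-[(2R)-5-methyl-2-(prop-1-en-2-yl)hex-4-en-1-yl]-7,8-dihydro-2H-chromene-2,5(6H)-dione (mixture at chromene C6 and C8), via Michael adduct ester 13 (not isolated)
Conditions: LDA (1.05 equiv), THF, −78 °C; then 10; then LDA (1.1 equiv), −78 → 20 °C; aq. NH4Cl
Reagents that add atoms: none
Why: Proposed new method: the lateral lithium anion of 12, an extended enolate with charge on the exocyclic carbon and on ring positions 5 and 3 of the pyranone, adds 1,4 to acrylate 10 (C6–C7); after proton transfer and a second deprotonation the regenerated anion acylates through ring position 5 on the new ester (C1–C9) with loss of methoxide, and the 5-acyl intermediate tautomerises back to the aromatic 2-pyranone. The closest known reaction types are the consecutive Michael–Claisen synthesis of cyclohexane-1,3-diones from ketone enolates and acrylates and the Staunton–Weinreb toluate-anion annulation, the pyranone being the enol lactone of the C8 ketone. Ring B closes by a 6-exo-trig acyl substitution (Dieckmann type), the only ring size the nucleophilic positions of the anion can reach on this ester. C7 and C5 are created as stereocentres but both remain epimerisable (C7 vinylogously α, C5 directly α to the C9 ketone), so no stereocontrol is asked of this step. It needs site selectivity: conjugate addition is favoured by the soft delocalised anion at low temperature, acylation at ring position 5 is enforced by the tether, and the isolated alkenes are inert to the base. Irreversible deprotonation of 14 at C7 (a vinylogous β-dicarbonyl position) should pull the Claisen equilibrium forward.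

Step 9
Reactants: 14
Product: 16 (2E)-3-[(3R)-2,2-dimethyl-3-(3-methylbut-2-en-1-yl)-5-[(2R)-5-methyl-2-(prop-1-en-2-yl)hex-4-en-1-yl]-6-oxocyclohexyl]-3-methoxyprop-2-enoic acid (mixture at ring C1 and C5; accompanied by its ring-C3 epimer, i.e. the C7 epimer), via enone acid 15 (not isolated)
Conditions: Me2CuLi (excess), TMSCl, Et2O–THF, −78 → 0 °C; then aq. HCl, 0 °C
Reagents that add atoms: lithium dimethylcuprate, [Li+].C[Cu-]C
Why: Cuprate addition–elimination at C8 (a vinylogous anhydride carbon whose leaving group is the lactone carboxylate) followed by a second 1,4-addition to enone 15 installs the gem-dimethyl group and opens the pyranone to the C4 acid with the C2=C3 geometry retained; C7 loses its acidity here without facial bias, so both C7 epimers are expected and are carried on together.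

Step 10
Reactants: 16; 17 but-3-en-2-one (methyl vinyl ketone)
Product: 18 (2E)-3-[(1S,3R)-2,2-dimethyl-3-(3-methylbut-2-en-1-yl)-5-[(2R)-5-methyl-2-(prop-1-en-2-yl)hex-4-en-1-yl]-6-oxo-1-(3-oxobutyl)cyclohexyl]-3-methoxyprop-2-enoic acid (mixture at ring C5)
Conditions: t-BuOK (2.2 equiv), THF–t-BuOH, −20 °C; then 17; aq. HCl
Reagents that add atoms: none
Why: Michael addition of the carboxylate–enolate dianion, in which the carboxylate keeps charge off C3 so that the ketone α-carbon C1 reacts; axial attack on the half-chair with equatorial C7 prenyl should place the new chain trans to the prenyl group and set C1.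

Step 11
Reactants: 18
Product: 19 methyl (2E)-3-[(1S,3R)-2,2-dimethyl-3-(3-methylbut-2-en-1-yl)-5-[(2R)-5-methyl-2-(prop-1-en-2-yl)hex-4-en-1-yl]-6-oxo-1-(3-oxobutyl)cyclohexyl]-3-methoxyprop-2-enoate (mixture at ring C5)
Conditions: TMSCHN2, PhMe–MeOH, 0 °C
Reagents that add atoms: (trimethylsilyl)diazomethane, C[Si](C)(C)C=[N+]=[N-]
Why: Neutral methyl esterification of the acid turns C4 into an acyl donor without affecting the ketones, the enol ether or the alkenes.

Step 12
Reactants: 19
Product: 20 methyl (2E)-3-[(1S,3R)-2,2-dimethyl-3-(3-methylbut-2-en-1-yl)-1-{3-methyl-3-[(trimethylsilyl)oxy]butyl}-5-[(2R)-5-methyl-2-(prop-1-en-2-yl)hex-4-en-1-yl]-6-oxocyclohexyl]-3-methoxyprop-2-enoate (mixture at ring C5)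
Conditions: MeMgBr, THF, −78 °C; then TMSCl, −78 → 20 °C
Reagents that add atoms: methylmagnesium bromide, C[Mg]Br; chlorotrimethylsilane, C[Si](C)(C)Cl
Why: Grignard 1,2-addition should be chemoselective for the unhindered side-chain methyl ketone over the doubly α-branched C9 ketone and the vinylogous carbonate ester, and the magnesium alkoxide is silylated in the same flask to protect the tertiary alcohol.

Step 13
Reactants: 20
Product: 21 2-methoxy-8,8-dimethyl-7-(3-methylbut-2-en-1-yl)-1-{3-methyl-3-[(trimethylsilyl)oxy]butyl}-5-[(2R)-5-methyl-2-(prop-1-en-2-yl)hex-4-en-1-yl]bicyclo[3.3.1]non-2-ene-4,9-dione (target numbering; C1, C5 and C7 arranged as in 26)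
Conditions: LiHMDS, THF, −78 → 20 °C; aq. NH4Cl; preparative HPLC
Reagents that add atoms: none
Why: Intramolecular Claisen (Dieckmann-type) C-acylation of the C5 lithium enolate by the C4 ester, held cis to C1 across the C2=C3 bond, closes ring A; only the cis-bridged bicycle can form, so C5 is set by C1, and the diastereomer built on the enantiomeric core (from the C7-epimeric series) is removed by HPLC.

Step 14
Reactants: 22 3,4-dihydroxybenzoic acid
Product: 23 tert-butyldimethylsilyl 3,4-bis[(tert-butyldimethylsilyl)oxy]benzoate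
Conditions: TBSCl (3.3 equiv), imidazole, DMF, 20 °C
Reagents that add atoms: tert-butyl(chloro)dimethylsilane, CC(C)(C)[Si](C)(C)Cl
Why: Exhaustive silylation protects the catechol and gives the silyl ester needed in step 15.

Step 15
Reactants: 23
Product: 24 3,4-bis[(tert-butyldimethylsilyl)oxy]benzoyl chloride
Conditions: (COCl)2, DMF (cat.), CH2Cl2, 0 → 20 °C
Reagents that add atoms: oxalyl chloride, ClC(=O)C(Cl)=O
Why: Vilsmeier-mediated conversion of the silyl ester into the acid chloride under neutral conditions leaves the aryl silyl ethers intact.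

Step 16
Reactants: 21; 24
Product: 25 3-{3,4-bis[(tert-butyldimethylsilyl)oxy]benzoyl}-2-methoxy-8,8-dimethyl-7-(3-methylbut-2-en-1-yl)-1-{3-methyl-3-[(trimethylsilyl)oxy]butyl}-5-[(2R)-5-methyl-2-(prop-1-en-2-yl)hex-4-en-1-yl]bicyclo[3.3.1]non-2-ene-4,9-dione (target numbering; configured as 26)
Conditions: LiTMP, THF, −78 °C; then 24, −78 → 0 °C
Reagents that add atoms: none
Why: α-Lithiation of the vinylogous ester at C3 (both bridgeheads are quaternary, so no competing site) and C-acylation by the acid chloride installs the aroyl group.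

Step 17
Reactants: 25
Product: 26 (1R,5R,7R)-3-(3,4-dihydroxybenzoyl)-4-hydroxy-1-(3-hydroxy-3-methylbutyl)-8,8-dimethyl-7-(3-methylbut-2-en-1-yl)-5-[(2R)-5-methyl-2-(prop-1-en-2-yl)hex-4-en-1-yl]bicyclo[3.3.1]non-3-ene-2,9-dione
Conditions: LiOH, dioxane–H2O (degassed, argon), 90 °C; then aq. HCl to pH 4, 0 °C
Reagents that add atoms: lithium hydroxide, [Li+].[OH-]
Why: Hydroxide addition–elimination cleaves the vinylogous methyl ester to the triketone enolate and the same basic medium removes the aryl silyl ethers and the tertiary trimethylsilyl ether, avoiding acid, which would cyclise the enol onto the alkenes.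

Compound list
1 | (S)-4-benzyloxazolidin-2-one | O=C1N[C@@H](Cc2ccccc2)CO1 | starting material
2 | 3-methylbut-2-enoyl chloride | CC(C)=CC(Cl)=O | starting material
3 | (S)-4-benzyl-3-(3-methylbut-2-enoyl)oxazolidin-2-one | CC(C)=CC(=O)N1[C@@H](Cc2ccccc2)COC1=O | intermediate
4 | 1-bromo-3-methylbut-2-ene | CC(C)=CCBr | starting material
5 | (S)-4-benzyl-3-[(2S)-5-methyl-2-(prop-1-en-2-yl)hex-4-enoyl]oxazolidin-2-one | C=C(C)[C@H](CC=C(C)C)C(=O)N1[C@@H](Cc2ccccc2)COC1=O | intermediate
6 | (S)-lavandulol, (2S)-5-methyl-2-(prop-1-en-2-yl)hex-4-en-1-ol | C=C(C)[C@H](CC=C(C)C)CO | intermediate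
7 | (3S)-3-(iodomethyl)-2,6-dimethylhepta-1,5-diene | C=C(C)[C@H](CC=C(C)C)CI | intermediate
8 | trimethyl phosphonoacetate | COC(=O)CP(=O)(OC)OC | starting material
9 | methyl (4R)-2-(dimethoxyphosphoryl)-7-methyl-4-(prop-1-en-2-yl)oct-6-enoate (mixture at C2) | C=C(C)[C@H](CC=C(C)C)CC(C(=O)OC)P(=O)(OC)OC | intermediate
10 | methyl (4R)-7-methyl-2-methylidene-4-(prop-1-en-2-yl)oct-6-enoate | C=C(C)[C@H](CC=C(C)C)CC(=C)C(=O)OC | intermediate
11 | 4-methoxy-6-methyl-2H-pyran-2-one | COC1=CC(=O)OC(C)=C1 | starting material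
12 | 4-methoxy-6-(4-methylpent-3-en-1-yl)-2H-pyran-2-one | COC1=CC(=O)OC(CCC=C(C)C)=C1 | intermediate
13 | methyl (4R)-2-[2-(4-methoxy-2-oxo-2H-pyran-6-yl)-5-methylhex-4-en-1-yl]-7-methyl-4-(prop-1-en-2-yl)oct-6-enoate (Michael adduct ester; mixture at the two new centres) | COC1=CC(=O)OC(=C1)C(CC=C(C)C)CC(C[C@@H](CC=C(C)C)C(C)=C)C(=O)OC | intermediate
14 | 4-methoxy-8-(3-methylbut-2-en-1-yl)-6-[(2R)-5-methyl-2-(prop-1-en-2-yl)hex-4-en-1-yl]-7,8-dihydro-2H-chromene-2,5(6H)-dione (mixture at C6 and C8) | COC1=CC(=O)OC2=C1C(=O)C(C[C@@H](CC=C(C)C)C(C)=C)CC2CC=C(C)C | intermediate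
15 | (2E)-3-methoxy-3-[2-methyl-3-(3-methylbut-2-en-1-yl)-5-[(2R)-5-methyl-2-(prop-1-en-2-yl)hex-4-en-1-yl]-6-oxocyclohex-1-en-1-yl]prop-2-enoic acid (enone acid; mixture at ring C3 and C5) | C=C(C)[C@H](CC=C(C)C)CC1CC(CC=C(C)C)C(C)=C(/C(OC)=C\C(O)=O)C1=O | intermediate
16 | (2E)-3-[(3R)-2,2-dimethyl-3-(3-methylbut-2-en-1-yl)-5-[(2R)-5-methyl-2-(prop-1-en-2-yl)hex-4-en-1-yl]-6-oxocyclohexyl]-3-methoxyprop-2-enoic acid (mixture at ring C1 and C5) | C=C(C)[C@H](CC=C(C)C)CC1C[C@@H](CC=C(C)C)C(C)(C)C(/C(OC)=C\C(O)=O)C1=O | intermediate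
17 | but-3-en-2-one | CC(=O)C=C | starting material
18 | (2E)-3-[(1S,3R)-2,2-dimethyl-3-(3-methylbut-2-en-1-yl)-5-[(2R)-5-methyl-2-(prop-1-en-2-yl)hex-4-en-1-yl]-6-oxo-1-(3-oxobutyl)cyclohexyl]-3-methoxyprop-2-enoic acid (mixture at ring C5) | C=C(C)[C@H](CC=C(C)C)CC1C[C@@H](CC=C(C)C)C(C)(C)[C@@](CCC(C)=O)(/C(OC)=C\C(O)=O)C1=O | intermediate
19 | methyl ester of 18 | C=C(C)[C@H](CC=C(C)C)CC1C[C@@H](CC=C(C)C)C(C)(C)[C@@](CCC(C)=O)(/C(OC)=C\C(=O)OC)C1=O | intermediate
20 | methyl (2E)-3-[(1S,3R)-2,2-dimethyl-3-(3-methylbut-2-en-1-yl)-1-{3-methyl-3-[(trimethylsilyl)oxy]butyl}-5-[(2R)-5-methyl-2-(prop-1-en-2-yl)hex-4-en-1-yl]-6-oxocyclohexyl]-3-methoxyprop-2-enoate (mixture at ring C5) | C=C(C)[C@H](CC=C(C)C)CC1C[C@@H](CC=C(C)C)C(C)(C)[C@@](CCC(C)(C)O[Si](C)(C)C)(/C(OC)=C\C(=O)OC)C1=O | intermediate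
21 | 2-methoxy-8,8-dimethyl-7-(3-methylbut-2-en-1-yl)-1-{3-methyl-3-[(trimethylsilyl)oxy]butyl}-5-[(2R)-5-methyl-2-(prop-1-en-2-yl)hex-4-en-1-yl]bicyclo[3.3.1]non-2-ene-4,9-dione (target numbering; configured as 26) | C=C(C)[C@H](CC=C(C)C)C[C@@]12C[C@@H](CC=C(C)C)C(C)(C)[C@@](CCC(C)(C)O[Si](C)(C)C)(C(OC)=CC1=O)C2=O | intermediate
22 | 3,4-dihydroxybenzoic acid | OC(=O)c1ccc(O)c(O)c1 | starting material
23 | tert-butyldimethylsilyl 3,4-bis[(tert-butyldimethylsilyl)oxy]benzoate | CC(C)(C)[Si](C)(C)OC(=O)c1ccc(O[Si](C)(C)C(C)(C)C)c(O[Si](C)(C)C(C)(C)C)c1 | intermediate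
24 | 3,4-bis[(tert-butyldimethylsilyl)oxy]benzoyl chloride | ClC(=O)c1ccc(O[Si](C)(C)C(C)(C)C)c(O[Si](C)(C)C(C)(C)C)c1 | intermediate
25 | 3-{3,4-bis[(tert-butyldimethylsilyl)oxy]benzoyl} derivative of 21 | C=C(C)[C@H](CC=C(C)C)C[C@@]12C[C@@H](CC=C(C)C)C(C)(C)[C@@](CCC(C)(C)O[Si](C)(C)C)(C(OC)=C(C(=O)c3ccc(O[Si](C)(C)C(C)(C)C)c(O[Si](C)(C)C(C)(C)C)c3)C1=O)C2=O | intermediate
26 | (1R,5R,7R)-3-(3,4-dihydroxybenzoyl)-4-hydroxy-1-(3-hydroxy-3-methylbutyl)-8,8-dimethyl-7-(3-methylbut-2-en-1-yl)-5-[(2R)-5-methyl-2-(prop-1-en-2-yl)hex-4-en-1-yl]bicyclo[3.3.1]non-3-ene-2,9-dione | C=C(C)[C@H](CC=C(C)C)C[C@@]12C[C@@H](CC=C(C)C)C(C)(C)[C@@](CCC(C)(C)O)(C(=O)C(C(=O)c3ccc(O)c(O)c3)=C1O)C2=O | target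

Total step count: 17. Longest linear sequence: 14 steps (steps 1–6, 8–13, 16, 17).

Steps most likely to fail

Step 8 (Proposed new method). The acylation through ring position 5 of the pyranone anion may not compete with simple proton quench of adduct 13, or the ester enolate may attack the lactone carbonyl, so the cascade may stop or stray. The fallback uses known chemistry and sets out from 10. Acrylate 10 and commercial 6-methylhept-5-en-2-one are joined by the known consecutive Michael–Claisen reaction of a methyl ketone with an acrylate (t-BuOK, THF, 0 → 20 °C). This forms the same two ring bonds and gives 4-(3-methylbut-2-en-1-yl)-6-[(2R)-5-methyl-2-(prop-1-en-2-yl)hex-4-en-1-yl]cyclohexane-1,3-dione F1. Pyranone annulation with bis(2,4,6-trichlorophenyl) malonate (PhBr, reflux) gives 4-hydroxy-8-(3-methylbut-2-en-1-yl)-6-[(2R)-5-methyl-2-(prop-1-en-2-yl)hex-4-en-1-yl]-7,8-dihydro-2H-chromene-2,5(6H)-dione F2; the regioisomer lactonised on the other enol oxygen is removed by chromatography. O-Methylation (Me2SO4, K2CO3, acetone) comes back to the route at 14.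

Step 9. The second methyl transfer to the tetrasubstituted, α-branched enone of 15 may stall, or the cuprate may enolise the substrate instead of adding. The fallback sets out from 14: the cuprate is limited to the first transfer and enone acid 15 is isolated. Corey–Chaykovsky cyclopropanation (Me3S(O)I, NaH, DMSO) should give (2E)-3-methoxy-3-{6-methyl-5-(3-methylbut-2-en-1-yl)-3-[(2R)-5-methyl-2-(prop-1-en-2-yl)hex-4-en-1-yl]-2-oxobicyclo[4.1.0]heptan-1-yl}prop-2-enoic acid F3. Reductive opening of the external cyclopropane bond of this conjugated cyclopropyl ketone (SmI2, THF, t-BuOH, DMPU) turns the cyclopropane methylene into the second methyl group and comes back at 16.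

Step 10. The ambident anion may react at C3 (α to the carboxyl) or at oxygen, or may fail to form the quaternary centre next to C8. The fallback sets out from 14: the step 9 mixture is worked up without water so that the enolate stays trapped as trimethylsilyl (2E)-3-[(5R)-6,6-dimethyl-5-(3-methylbut-2-en-1-yl)-3-[(2R)-5-methyl-2-(prop-1-en-2-yl)hex-4-en-1-yl]-2-[(trimethylsilyl)oxy]cyclohex-1-en-1-yl]-3-methoxyprop-2-enoate F4. A Mukaiyama–Michael addition of this regiodefined enol silane to 17 (BF3·OEt2, CH2Cl2, −78 °C), followed by aqueous work-up, forms the C1–C10 bond at the enol silane carbon and comes back at 18.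

Further compounds
F1 | step 8 | 4-(3-methylbut-2-en-1-yl)-6-[(2R)-5-methyl-2-(prop-1-en-2-yl)hex-4-en-1-yl]cyclohexane-1,3-dione | O=C1CC(=O)C(CC=C(C)C)CC1C[C@@H](CC=C(C)C)C(C)=C
F2 | step 8 | 4-hydroxy-8-(3-methylbut-2-en-1-yl)-6-[(2R)-5-methyl-2-(prop-1-en-2-yl)hex-4-en-1-yl]-7,8-dihydro-2H-chromene-2,5(6H)-dione | OC1=CC(=O)OC2=C1C(=O)C(C[C@@H](CC=C(C)C)C(C)=C)CC2CC=C(C)C
F3 | step 9 | (2E)-3-methoxy-3-{6-methyl-5-(3-methylbut-2-en-1-yl)-3-[(2R)-5-methyl-2-(prop-1-en-2-yl)hex-4-en-1-yl]-2-oxobicyclo[4.1.0]heptan-1-yl}prop-2-enoic acid | C=C(C)[C@H](CC=C(C)C)CC1CC(CC=C(C)C)C2(C)CC2(/C(OC)=C\C(O)=O)C1=O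
F4 | step 10 | trimethylsilyl (2E)-3-[(5R)-6,6-dimethyl-5-(3-methylbut-2-en-1-yl)-3-[(2R)-5-methyl-2-(prop-1-en-2-yl)hex-4-en-1-yl]-2-[(trimethylsilyl)oxy]cyclohex-1-en-1-yl]-3-methoxyprop-2-enoate | C=C(C)[C@H](CC=C(C)C)CC1C[C@@H](CC=C(C)C)C(C)(C)C(/C(OC)=C\C(=O)O[Si](C)(C)C)=C1O[Si](C)(C)C
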